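**Plan**

1. Labdane numbering is used: ring A = C1–C5 and C10; ring B = C5–C10; side chain C11–C16; C17 on C8; C18/C19 on C4; C20 on C10. Retrosynthetic cuts, in order: ester C15–O; C14–C15 and C13–C16 (back to a C13≡C14 alkyne); C7=C8 (ring B); C8–C17; C4–C5 (ring A); C5=C6; C9–C10.
2. Enabling feature: ring B holds a single alkene, C7=C8, and its two carbons are the ends of the chain C7–C6–C5–C10–C9–C8. Both can therefore be carbonyl carbons (C7 an aldehyde, C8 a methyl ketone already carrying C17), two centres of like polarity that low-valent titanium joins and deoxygenates, so the alkene position is fixed by construction.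
3. Forward: geraniol and hex-5-ynoic acid give an ester; an enantioselective Ireland–Claisen rearrangement makes C9–C10; ring A arises by epoxide/allylsilane cyclisation (C4–C5); ring B closes last by McMurry coupling (C7=C8); then C3 inversion, side-chain completion and esterification.
4. Stereochemistry: C9 and quaternary C10 come from the chair Claisen transition state of an (E)-alkene and a Z(O) boron enolate under a C2-symmetric diazaborolidine. C3 is first set (R) by Shi epoxidation, which matches the chair that places the C5 substituent trans to the C9 arm. C3 is then inverted to the axial (S) alcohol by oxidation and LiBH(s-Bu)3. The (13E) alkene comes from syn-carboalumination; the acid stereocentre is bought.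
5. Helpers: the C3 alcohol is carried unprotected in its equatorial form until step 10; the alkyne carries SiMe3 from step 3 to step 12.

Key step: step 9

Assumption: (S)-3-methylpentanoic acid is bought; the (S,S)-bromoborane is taken to give acid 5 and the D-fructose-derived Shi ketone the (R)-epoxide 8, and the antipodal controller or ketone is used if a test run shows the opposite sense.

**Route**

Step 1
Reactants: 1 geraniol; 2 hex-5-ynoic acid
Product: 3 geranyl hex-5-ynoate
Conditions: DCC, DMAP (cat.), CH2Cl2, 0 °C → rt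
Reagents that add atoms: none
Why: Steglich esterification of a primary allylic alcohol under neutral conditions, which keeps the (E)-alkene geometry and the terminal alkyne; no stereocentre is formed.

Step 2
Reactants: 3 geranyl hex-5-ynoate
Product: 5 (2S,3R)-2-(but-3-yn-1-yl)-3-ethenyl-3,7-dimethyloct-6-enoic acid, via Z(O) boron ketene acetal 4 (not isolated)
Conditions: (S,S)-1,2-diphenylethylenediamine bis[3,5-bis(trifluoromethyl)benzenesulfonamide], BBr3, CH2Cl2, rt, then vacuum; 3, i-Pr2NEt, CH2Cl2, −78 °C, then −20 → 4 °C; aq. work-up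
Reagents that add atoms: none
Why: Enantioselective Ireland–Claisen rearrangement through a chiral boron ketene acetal: in the chair transition state the (E)-C5=C10 alkene holds the C1 chain equatorial and C20 axial while the Z(O) enolate holds the butynyl arm equatorial, which fixes the C9/C10 relative configuration, and the C2-symmetric diazaborolidine on boron selects the enolate face, so that quaternary C10 and tertiary C9 are set together.

Step 3
Reactants: 5 (2S,3R)-2-(but-3-yn-1-yl)-3-ethenyl-3,7-dimethyloct-6-enoic acid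
Product: 7 (3S,4R)-4-ethenyl-4,8-dimethyl-3-[4-(trimethylsilyl)but-3-yn-1-yl]non-7-en-2-one, via bis-silyl ketal 6 (not isolated)
Conditions: MeLi (5 equiv), THF, 0 °C → rt; TMSCl (excess), 0 °C; 1 M HCl
Reagents that add atoms: methyllithium, [Li]C; chlorotrimethylsilane, C[Si](C)(C)Cl
Why: Carboxylic acid to methyl ketone by organolithium addition: MeLi adds once to the lithium carboxylate and the gem-dialkoxide is trapped by TMSCl and hydrolysed, which prevents over-addition, while the acetylide formed at the same time is C-silylated in the same quench; C9 is not enolised and no stereocentre is touched.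

Step 4
Reactants: 7 (3S,4R)-4-ethenyl-4,8-dimethyl-3-[4-(trimethylsilyl)but-3-yn-1-yl]non-7-en-2-one
Product: 8 (3S,4R)-6-[(2R)-3,3-dimethyloxiran-2-yl]-4-ethenyl-4-methyl-3-[4-(trimethylsilyl)but-3-yn-1-yl]hexan-2-one
Conditions: D-fructose-derived Shi ketone (30 mol %), KHSO5 (Oxone), K2CO3, Bu4NHSO4, MeCN–CH2(OMe)2–aq. Na2B4O7 buffer, 0 °C
Reagents that add atoms: potassium peroxymonosulfate, [K+].[O-]S(=O)(=O)OO
Why: Shi asymmetric epoxidation: the chiral dioxirane attacks only the electron-rich trisubstituted C3=C4 alkene (the monosubstituted vinyl on a quaternary carbon and the silyl alkyne are inert) through a spiro transition state that should give the (R) configuration at C3 under catalyst control.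

Step 5
Reactants: 8 (3S,4R)-6-[(2R)-3,3-dimethyloxiran-2-yl]-4-ethenyl-4-methyl-3-[4-(trimethylsilyl)but-3-yn-1-yl]hexan-2-one
Product: 10 (2S,3S)-3-acetyl-2-{2-[(2R)-3,3-dimethyloxiran-2-yl]ethyl}-2-methyl-7-(trimethylsilyl)hept-6-ynal, via ozonide 9 (not isolated)
Conditions: O3, CH2Cl2, −78 °C (Sudan red end-point); Me2S, −78 °C → rt
Reagents that add atoms: ozone, [O-][O+]=O
Why: Ozonolysis with reductive work-up: the vinyl group is the only alkene left and reacts far faster than the silyl alkyne, which turns C5 into the aldehyde and removes the former C1 of geraniol as formaldehyde; the epoxide and both stereocentres are untouched.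

Step 6
Reactants: 10 (2S,3S)-3-acetyl-2-{2-[(2R)-3,3-dimethyloxiran-2-yl]ethyl}-2-methyl-7-(trimethylsilyl)hept-6-ynal
Product: 11 (3S,4R)-6-[(2R)-3,3-dimethyloxiran-2-yl]-4-methyl-3-[4-(trimethylsilyl)but-3-yn-1-yl]-4-[(1Z)-3-(trimethylsilyl)prop-1-en-1-yl]hexan-2-one
Conditions: [Ph3PCH2CH2SiMe3]I, n-BuLi, THF, −78 → 0 °C; then 10, −78 °C → rt
Reagents that add atoms: [2-(trimethylsilyl)ethyl]triphenylphosphonium iodide, C[Si](C)(C)CC[P+](c1ccccc1)(c1ccccc1)c1ccccc1.[I-]
Why: Wittig olefination with a β-silyl ylide (Seyferth–Fleming allylsilane synthesis): the ylide, used in slight excess at low temperature, reacts at the aldehyde and not at the α-branched ketone, and the C5=C6 geometry (Z expected) does not matter because it is erased in step 7.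

Step 7
Reactants: 11 (3S,4R)-6-[(2R)-3,3-dimethyloxiran-2-yl]-4-methyl-3-[4-(trimethylsilyl)but-3-yn-1-yl]-4-[(1Z)-3-(trimethylsilyl)prop-1-en-1-yl]hexan-2-one
Product: 12 (3S)-3-[(1R,2S,4R)-2-ethenyl-4-hydroxy-1,3,3-trimethylcyclohexyl]-7-(trimethylsilyl)hept-6-yn-2-one
Conditions: BF3·OEt2 (1.2 equiv), CH2Cl2, −78 °C; aq. NaHCO3
Reagents that add atoms: none
Why: Allylsilane-terminated epoxide cyclisation (cation–olefin cyclisation with Sakurai-type termination): BF3 opens the epoxide at tertiary C4, the allylsilane γ-carbon C5 attacks anti to the breaking C4–O bond through a chair in which the C3–O bond, the C9 arm on C10 and the C5 alkene are equatorial and C20 is axial, so that C5 is set with its vinyl group trans to the C9 arm, and loss of silicon from the β-silyl cation leaves the C6=C7 vinyl group.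

Step 8
Reactants: 12 (3S)-3-[(1R,2S,4R)-2-ethenyl-4-hydroxy-1,3,3-trimethylcyclohexyl]-7-(trimethylsilyl)hept-6-yn-2-one
Product: 13 2-{(1S,2R,5R)-5-hydroxy-2,6,6-trimethyl-2-[(3S)-2-oxo-7-(trimethylsilyl)hept-6-yn-3-yl]cyclohexyl}acetaldehyde
Conditions: PdCl2(PhCN)2 (12 mol %), CuCl2·2H2O (12 mol %), AgNO2 (6 mol %), O2 (1 atm), t-BuOH–MeNO2 15:1, rt
Reagents that add atoms: dioxygen, O=O
Why: Aldehyde-selective (anti-Markovnikov) Wacker oxidation with nitrite co-catalysis: oxygen is delivered to the terminal carbon C7 of the vinyl group, a preference that the two quaternary neighbours of C5 should reinforce, while the ketone, the secondary alcohol and the silyl alkyne are tolerated.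

Step 9
Reactants: 13 2-{(1S,2R,5R)-5-hydroxy-2,6,6-trimethyl-2-[(3S)-2-oxo-7-(trimethylsilyl)hept-6-yn-3-yl]cyclohexyl}acetaldehyde
Product: 14 (2R,4aS,5R,8aS)-1,1,4a,6-tetramethyl-5-[4-(trimethylsilyl)but-3-yn-1-yl]-1,2,3,4,4a,5,8,8a-octahydronaphthalen-2-ol
Conditions: TiCl3(DME)1.5, Zn–Cu couple, DME, reflux; 13 added by syringe pump over 30 h (high dilution)
Reagents that add atoms: none
Why: Low-valent titanium transfers one electron to each carbonyl; the C7 and C8 ketyl carbons, both electrophilic before reduction, couple on the metal to a titanium 1,2-diolate, which is then deoxygenated to the C7=C8 alkene (intramolecular McMurry keto–aldehyde coupling; the closest known type is the McMurry synthesis of 1-methylcycloalkenes from ω-oxo aldehydes). Ring B closes as a six-membered pinacol-type ketyl–ketyl coupling across the 1,6-dicarbonyl C7–C6–C5–C10–C9–C8, whose two arms sit trans-diequatorial on ring A. No stereocentre is formed: C5, C9 and C10 are spectators and the ring allows only one alkene geometry. The step must place the double bond at C7=C8 and nowhere else, and it does so by construction, because the alkene arises exactly between the two former carbonyl carbons, so the Δ8(9) and Δ8(17) isomers of elimination chemistry cannot form. Intramolecular coupling is secured over pinacol dimers by slow addition at high dilution, and chemoselectivity by the absence of a third carbonyl (C3 is carried as the free alcohol, the alkyne is capped by silicon).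

Step 10
Reactants: 14 (2R,4aS,5R,8aS)-1,1,4a,6-tetramethyl-5-[4-(trimethylsilyl)but-3-yn-1-yl]-1,2,3,4,4a,5,8,8a-octahydronaphthalen-2-ol
Product: 15 (4aS,5R,8aS)-1,1,4a,6-tetramethyl-5-[4-(trimethylsilyl)but-3-yn-1-yl]-3,4,4a,5,8,8a-hexahydronaphthalen-2(1H)-one
Conditions: Dess–Martin periodinane, NaHCO3, CH2Cl2, 0 °C → rt
Reagents that add atoms: none
Why: Dess–Martin oxidation of the equatorial C3 alcohol to the ketone, a mild non-acidic oxidation that leaves the trisubstituted alkene and the silyl alkyne alone and clears the helper configuration at C3.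

Step 11
Reactants: 15 (4aS,5R,8aS)-1,1,4a,6-tetramethyl-5-[4-(trimethylsilyl)but-3-yn-1-yl]-3,4,4a,5,8,8a-hexahydronaphthalen-2(1H)-one
Product: 16 (2S,4aS,5R,8aS)-1,1,4a,6-tetramethyl-5-[4-(trimethylsilyl)but-3-yn-1-yl]-1,2,3,4,4a,5,8,8a-octahydronaphthalen-2-ol
Conditions: LiBH(s-Bu)3, THF, −78 °C; then H2O
Reagents that add atoms: none
Why: Ketone reduction with a bulky trialkylborohydride: LiBH(s-Bu)3 attacks the 4,4-dimethyl-3-ketone of the trans-decalin from the equatorial side, avoiding the 1,3-diaxial hydrogens at C1 and C5, which should give the axial (3S) alcohol anti to C20.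

Step 12
Reactants: 16 (2S,4aS,5R,8aS)-1,1,4a,6-tetramethyl-5-[4-(trimethylsilyl)but-3-yn-1-yl]-1,2,3,4,4a,5,8,8a-octahydronaphthalen-2-ol
Product: 17 (2S,4aS,5R,8aS)-5-(but-3-yn-1-yl)-1,1,4a,6-tetramethyl-1,2,3,4,4a,5,8,8a-octahydronaphthalen-2-ol
Conditions: K2CO3, MeOH, rt
Reagents that add atoms: none
Why: Base-mediated protodesilylation of the alkynylsilane in methanol, which frees the terminal alkyne needed for carbometalation and affects nothing else.

Step 13
Reactants: 17 (2S,4aS,5R,8aS)-5-(but-3-yn-1-yl)-1,1,4a,6-tetramethyl-1,2,3,4,4a,5,8,8a-octahydronaphthalen-2-ol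
Product: 19 (2S,4aS,5R,8aS)-5-[(3E)-5-hydroxy-3-methylpent-3-en-1-yl]-1,1,4a,6-tetramethyl-1,2,3,4,4a,5,8,8a-octahydronaphthalen-2-ol, via alkenylalane 18 (not isolated)
Conditions: AlMe3 (4 equiv), Cp2ZrCl2 (0.5 equiv), CH2Cl2, 0 °C → rt; evaporate excess AlMe3; n-BuLi, THF–hexane, −78 °C; (CH2O)n, → rt
Reagents that add atoms: trimethylaluminium, C[Al](C)C; paraformaldehyde (as formaldehyde), C=O
Why: Negishi zirconium-catalysed carboalumination: AlMe3 adds syn across the terminal alkyne with methyl at the internal carbon C13, and the alkenylalane, activated as its ate complex, is hydroxymethylated with retention by formaldehyde, which sets the (13E) alkene; the C3 hydroxyl is carried as its aluminium alkoxide and the trisubstituted ring alkene does not react.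

Step 14
Reactants: 19 (2S,4aS,5R,8aS)-5-[(3E)-5-hydroxy-3-methylpent-3-en-1-yl]-1,1,4a,6-tetramethyl-1,2,3,4,4a,5,8,8a-octahydronaphthalen-2-ol; 20 (S)-3-methylpentanoic acid
Product: 21 (2E)-5-[(2S,4aS,5R,8aS)-2-hydroxy-1,1,4a,6-tetramethyl-1,2,3,4,4a,5,8,8a-octahydronaphthalen-5-yl]-3-methylpent-2-en-1-yl (3S)-3-methylpentanoate
Conditions: EDC·HCl, DMAP (cat.), CH2Cl2, 0 °C
Reagents that add atoms: none
Why: Carbodiimide (Steglich) esterification, selective for the primary allylic C15 hydroxyl over the axial neopentyl-type C3 hydroxyl; the acid stereocentre is β to the carbonyl and cannot epimerise.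

**Compound list**

1 | geraniol, (2E)-3,7-dimethylocta-2,6-dien-1-ol | OC/C=C(\C)CCC=C(C)C | starting material
2 | hex-5-ynoic acid | C#CCCCC(=O)O | starting material
3 | geranyl hex-5-ynoate | C#CCCCC(=O)OC/C=C(\C)CCC=C(C)C | intermediate
4 | Z(O) boron ketene acetal of 3, boron held in the (4S,5S)-1,3-bis{[3,5-bis(trifluoromethyl)phenyl]sulfonyl}-4,5-diphenyl-1,3,2-diazaborolidine (not isolated) | C#CCC/C=C(\OB1N(S(=O)(=O)c2cc(C(F)(F)F)cc(C(F)(F)F)c2)[C@@H](c2ccccc2)[C@H](c2ccccc2)N1S(=O)(=O)c1cc(C(F)(F)F)cc(C(F)(F)F)c1)OC/C=C(\C)CCC=C(C)C | intermediate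
5 | (2S,3R)-2-(but-3-yn-1-yl)-3-ethenyl-3,7-dimethyloct-6-enoic acid | C#CCC[C@H](C(=O)O)[C@@](C)(C=C)CCC=C(C)C | intermediate
6 | bis(trimethylsilyl) ketal of 7 (not isolated) | C[Si](C)(C)C#CCC[C@H](C(C)(O[Si](C)(C)C)O[Si](C)(C)C)[C@@](C)(C=C)CCC=C(C)C | intermediate
7 | (3S,4R)-4-ethenyl-4,8-dimethyl-3-[4-(trimethylsilyl)but-3-yn-1-yl]non-7-en-2-one | C[Si](C)(C)C#CCC[C@H](C(C)=O)[C@@](C)(C=C)CCC=C(C)C | intermediate
8 | (3S,4R)-6-[(2R)-3,3-dimethyloxiran-2-yl]-4-ethenyl-4-methyl-3-[4-(trimethylsilyl)but-3-yn-1-yl]hexan-2-one | C[Si](C)(C)C#CCC[C@H](C(C)=O)[C@@](C)(C=C)CC[C@H]1OC1(C)C | intermediate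
9 | ozonide (1,2,4-trioxolane) of the vinyl group of 8 (not isolated) | C[Si](C)(C)C#CCC[C@H](C(C)=O)[C@@](C)(C1OCOO1)CC[C@H]2OC2(C)C | intermediate
10 | (2S,3S)-3-acetyl-2-{2-[(2R)-3,3-dimethyloxiran-2-yl]ethyl}-2-methyl-7-(trimethylsilyl)hept-6-ynal | C[Si](C)(C)C#CCC[C@H](C(C)=O)[C@@](C)(C=O)CC[C@H]1OC1(C)C | intermediate
11 | (3S,4R)-6-[(2R)-3,3-dimethyloxiran-2-yl]-4-methyl-3-[4-(trimethylsilyl)but-3-yn-1-yl]-4-[(1Z)-3-(trimethylsilyl)prop-1-en-1-yl]hexan-2-one | C[Si](C)(C)C#CCC[C@H](C(C)=O)[C@@](C)(/C=C\C[Si](C)(C)C)CC[C@H]1OC1(C)C | intermediate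
12 | (3S)-3-[(1R,2S,4R)-2-ethenyl-4-hydroxy-1,3,3-trimethylcyclohexyl]-7-(trimethylsilyl)hept-6-yn-2-one | C[Si](C)(C)C#CCC[C@H](C(C)=O)[C@]1(C)CC[C@@H](O)C(C)(C)[C@H]1C=C | intermediate
13 | 2-{(1S,2R,5R)-5-hydroxy-2,6,6-trimethyl-2-[(3S)-2-oxo-7-(trimethylsilyl)hept-6-yn-3-yl]cyclohexyl}acetaldehyde | C[Si](C)(C)C#CCC[C@H](C(C)=O)[C@]1(C)CC[C@@H](O)C(C)(C)[C@H]1CC=O | intermediate
14 | (2R,4aS,5R,8aS)-1,1,4a,6-tetramethyl-5-[4-(trimethylsilyl)but-3-yn-1-yl]-1,2,3,4,4a,5,8,8a-octahydronaphthalen-2-ol (C3 hydroxyl equatorial, cis to C20) | C[Si](C)(C)C#CCC[C@@H]1C(C)=CC[C@@H]2C(C)(C)[C@H](O)CC[C@@]12C | intermediate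
15 | (4aS,5R,8aS)-1,1,4a,6-tetramethyl-5-[4-(trimethylsilyl)but-3-yn-1-yl]-3,4,4a,5,8,8a-hexahydronaphthalen-2(1H)-one | C[Si](C)(C)C#CCC[C@@H]1C(C)=CC[C@@H]2C(C)(C)C(=O)CC[C@@]12C | intermediate
16 | (2S,4aS,5R,8aS)-1,1,4a,6-tetramethyl-5-[4-(trimethylsilyl)but-3-yn-1-yl]-1,2,3,4,4a,5,8,8a-octahydronaphthalen-2-ol (C3 hydroxyl axial, anti to C20) | C[Si](C)(C)C#CCC[C@@H]1C(C)=CC[C@@H]2C(C)(C)[C@@H](O)CC[C@@]12C | intermediate
17 | (2S,4aS,5R,8aS)-5-(but-3-yn-1-yl)-1,1,4a,6-tetramethyl-1,2,3,4,4a,5,8,8a-octahydronaphthalen-2-ol | C#CCC[C@@H]1C(C)=CC[C@@H]2C(C)(C)[C@@H](O)CC[C@@]12C | intermediate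
18 | (E)-alkenyl(dimethyl)alane from 17, C3 oxygen as its dimethylaluminium alkoxide (not isolated) | C[Al](C)/C=C(\C)CC[C@@H]1C(C)=CC[C@@H]2C(C)(C)[C@@H](O[Al](C)C)CC[C@@]12C | intermediate
19 | (2S,4aS,5R,8aS)-5-[(3E)-5-hydroxy-3-methylpent-3-en-1-yl]-1,1,4a,6-tetramethyl-1,2,3,4,4a,5,8,8a-octahydronaphthalen-2-ol | OC/C=C(\C)CC[C@@H]1C(C)=CC[C@@H]2C(C)(C)[C@@H](O)CC[C@@]12C | intermediate
20 | (S)-3-methylpentanoic acid | CC[C@H](C)CC(=O)O | starting material
21 | (2E)-5-[(2S,4aS,5R,8aS)-2-hydroxy-1,1,4a,6-tetramethyl-1,2,3,4,4a,5,8,8a-octahydronaphthalen-5-yl]-3-methylpent-2-en-1-yl (3S)-3-methylpentanoate (CNP0307530.1) | CC[C@H](C)CC(=O)OC/C=C(\C)CC[C@@H]1C(C)=CC[C@@H]2C(C)(C)[C@@H](O)CC[C@@]12C | target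

**Step count and risks**

Total steps: 14. Longest linear sequence: 14 steps (geraniol and hex-5-ynoic acid to 21).

Step 7 (ring A closure). What may go wrong: the activated epoxide may rearrange by hydride shift to the isopropyl ketone or open at C3 to a five-membered ring, or the chair may discriminate the two faces of C5 poorly. Fallback, radical instead of cationic ring closure: it sets out from aldehyde 10 and returns at keto-aldehyde 13, so steps 6 to 8 are bypassed. A Horner–Wadsworth–Emmons reaction (triethyl phosphonoacetate, LiCl, DBU) should give the (E)-enoate F1. Cp2TiCl (trivalent titanium, from Cp2TiCl2 and Zn) then opens the epoxide to the C4 tertiary radical, which adds 6-exo to C5 of the enoate and gives the hydroxy ester F2. The methyl ketone is masked as its dioxolane F3 (ethylene glycol, TsOH), the ester is reduced to the aldehyde F4 (i-Bu2AlH, −78 °C), and mild aqueous acid releases 13.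

Step 8 (vinyl to aldehyde). What may go wrong: slow coordination of the shielded vinyl group to palladium, with leakage to the Markovnikov C6 ketone or attack on the alkyne. Fallback, hydroboration in place of direct oxidation: it sets out from 12 and returns at 13. RhCl(PPh3)3-catalysed hydroboration with catecholborane, which takes the alkene in preference to the ketone, followed by NaBO3·4H2O, should give the primary alcohol F5. TEMPO/PhI(OAc)2 then oxidises the primary alcohol selectively to 13.

Step 9 (key step). What may go wrong: intermolecular pinacol coupling, arrest at the diol stage, or epimerisation at C9 through a titanium enolate. Fallback, olefin metathesis in place of carbonyl coupling: it sets out from 13 and returns at 14. Methylenation of both carbonyls (Ph3P=CH2; Cp2TiMe2 for the ketone if it enolises) should give the diene F6. Ring-closing metathesis with the second-generation Grubbs catalyst then forms C7=C8 with loss of ethylene.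

Further compounds
F1 | step 7 | ethyl (2E,4R,5S)-5-acetyl-4-{2-[(2R)-3,3-dimethyloxiran-2-yl]ethyl}-4-methyl-9-(trimethylsilyl)non-2-en-8-ynoate | C[Si](C)(C)C#CCC[C@H](C(C)=O)[C@@](C)(/C=C/C(=O)OCC)CC[C@H]1OC1(C)C
F2 | step 7 | ethyl 2-{(1S,2R,5R)-5-hydroxy-2,6,6-trimethyl-2-[(3S)-2-oxo-7-(trimethylsilyl)hept-6-yn-3-yl]cyclohexyl}acetate | C[Si](C)(C)C#CCC[C@H](C(C)=O)[C@]1(C)CC[C@@H](O)C(C)(C)[C@H]1CC(=O)OCC
F3 | step 7 | dioxolane of F2 (2-methyl-1,3-dioxolan-2-yl in place of acetyl) | C[Si](C)(C)C#CCC[C@H](C1(C)OCCO1)[C@]2(C)CC[C@@H](O)C(C)(C)[C@H]2CC(=O)OCC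
F4 | step 7 | aldehyde from F3 (CH2CHO in place of CH2CO2Et, dioxolane kept) | C[Si](C)(C)C#CCC[C@H](C1(C)OCCO1)[C@]2(C)CC[C@@H](O)C(C)(C)[C@H]2CC=O
F5 | step 8 | (3S)-3-[(1R,2S,4R)-4-hydroxy-2-(2-hydroxyethyl)-1,3,3-trimethylcyclohexyl]-7-(trimethylsilyl)hept-6-yn-2-one | C[Si](C)(C)C#CCC[C@H](C(C)=O)[C@]1(C)CC[C@@H](O)C(C)(C)[C@H]1CCO
F6 | step 9 | diene from 13 by double methylenation (allyl on C5, isopropenyl on C9) | C[Si](C)(C)C#CCC[C@H](C(C)=C)[C@]1(C)CC[C@@H](O)C(C)(C)[C@H]1CC=C
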